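**Strategy.** The carbocycle is a dearomatised acylphloroglucinol: its enol C–OH, pyranone O–C= and ring C=O carbons alternate with the acyl-bearing, quaternary and side-chain-bearing carbons. This 1,3,5-oxygen pattern is exploited by building the ring first as an aromatic phloroglucinol ether in a Danheiser benzannulation. Ethoxyacetylene is inserted into a 3-siloxycyclobutenone (from a pinene-derived siloxyalkyne and a glutarate-derived ketene). In one operation this joins the phenol carbon to the ring CH that later carries the pyranone carbonyl, and the ethoxy-bearing carbon to the future quaternary carbon. Acylation, ligand-controlled dearomative prenylation and displacement of ethoxide by the side-chain hydroxyl then finish the cis-dimethylpyranone core.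

Key step: step 7

Remark: the target is an enolised β-triketone; the tautomer drawn is taken as the structure and the others equilibrate with it.
Remark: the side-chain methyl ester is assumed not to lactonise onto the neighbouring phenol under the neutral or buffered conditions used; a lactone, if formed, would be opened in the last step all the same.

Step 1
Reactants: 1 (1R,5R)-(+)-α-pinene
Product: 2 cis-pinonic acid (2-[(1S,3S)-3-acetyl-2,2-dimethylcyclobutyl]acetic acid)
Conditions: RuCl3·xH2O (cat.), NaIO4, CCl4/MeCN/H2O, rt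
Reagents that add atoms: sodium periodate ([Na+].[O-]I(=O)(=O)=O); water (O)
Why: RuO4 formed in situ should cleave the trisubstituted ring alkene to the methyl ketone and the carboxylic acid (oxidative alkene cleavage), a carbon–carbon cleavage that keeps the cis-1,3-disubstituted cyclobutane and both of its stereocentres.

Step 2
Reactants: 2 cis-pinonic acid
Product: 3 methyl 2-[(1S,3S)-3-acetyl-2,2-dimethylcyclobutyl]acetate
Conditions: MeI, K2CO3, DMF, rt
Reagents that add atoms: iodomethane (CI)
Why: O-alkylation of the carboxylate under weakly basic conditions should give the methyl ester without epimerising the ring carbon next to the ketone.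

Step 3
Reactants: 3 methyl cis-pinonate
Product: 4 methyl 2-[(1S,3R)-2,2-dimethyl-3-(prop-1-en-2-yl)cyclobutyl]acetate
Conditions: Ph3PCH3Br, KOtBu, THF, 0 °C → rt
Reagents that add atoms: methyltriphenylphosphonium bromide (C[P+](c1ccccc1)(c1ccccc1)c1ccccc1.[Br-])
Why: Wittig methylenation is chemoselective for the ketone over the ester and, run cold with a non-stabilised ylide, should not epimerise the adjacent ring stereocentre.

Step 4
Reactants: 4 isopropenyl ester
Product: 5 siloxyalkyne (triisopropyl({3-[(1S,3R)-2,2-dimethyl-3-(prop-1-en-2-yl)cyclobutyl]prop-1-yn-1-yl}oxy)silane)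
Conditions: CH2Br2, LiTMP, THF, −78 °C; then n-BuLi, −78 → 0 °C; then TIPSOTf, −78 °C → rt
Reagents that add atoms: dibromomethane (BrCBr); triisopropylsilyl trifluoromethanesulfonate (CC(C)[Si](C(C)C)(C(C)C)OS(=O)(=O)C(F)(F)F)
Why: Kowalski ester homologation: addition of LiCHBr2, enolisation, bromine–lithium exchange and 1,2-shift should give the lithium ynolate, which the bulky silyl triflate traps on oxygen.

Step 5
Reactants: 6 3-propylglutaric anhydride
Product: 7 (3R)-3-(2-methoxy-2-oxoethyl)hexanoic acid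
Conditions: (DHQ)2AQN (10 mol %), MeOH, Et2O, −40 °C
Reagents that add atoms: methanol (CO)
Why: Alkaloid-catalysed desymmetrising methanolysis of the prochiral anhydride sets the hexanoate stereocentre; the quinine-derived catalyst is expected to give the (R)-half-ester by analogy with other 3-alkylglutaric anhydrides, and the quinidine-derived pseudoenantiomer would give the antipode.

Step 6
Reactants: 7 (R)-half-ester, 5 siloxyalkyne
Product: 10 3-siloxycyclobutenone (methyl (3S)-3-[3-{[(1S,3R)-2,2-dimethyl-3-(prop-1-en-2-yl)cyclobutyl]methyl}-4-oxo-2-(triisopropylsilyloxy)cyclobut-2-en-1-yl]hexanoate), via acid chloride 8 (not isolated), via ketene 9 (not isolated)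
Conditions: 7 (2 equiv), (COCl)2, DMF (cat.), CH2Cl2, 0 °C → rt, evaporate; then 5, Et3N (slow addition), toluene, rt → 40 °C
Reagents that add atoms: none
Why: Dehydrochlorination of the acid chloride gives the aldoketene, which should add to the electron-rich siloxyalkyne in a regioselective [2+2] (ketene carbonyl carbon to the alkyne carbon remote from oxygen); the new ring CH stereocentre is not controlled and does not need to be, since it becomes aromatic in step 7.

Step 7
Reactants: 10 3-siloxycyclobutenone, 11 ethoxyacetylene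
Product: 16 pentasubstituted phenol (methyl (3S)-3-[3-{[(1S,3R)-2,2-dimethyl-3-(prop-1-en-2-yl)cyclobutyl]methyl}-4-ethoxy-6-hydroxy-2-(triisopropylsilyloxy)phenyl]hexanoate), via vinylketene 12 (not isolated), via vinylcyclobutenone 13 (not isolated), via dienylketene 14 (not isolated), via cyclohexadienone 15 (not isolated)
Conditions: 11 (3 equiv), toluene, 80 °C, sealed tube
Reagents that add atoms: none
Why: Heating should open the cyclobutenone by 4π electrocyclic cleavage of its C(=O)–CH bond to vinylketene 12; the ketene then adds ethoxyacetylene in a regioselective [2+2] (ketene carbonyl carbon to the CH terminus, ketene α-carbon to the ethoxy-bearing carbon) to give 13, whose 4π opening gives dienylketene 14. The six-membered ring closes by 6π electrocyclisation of 14 (bond between the ketene carbon and the side-chain-bearing terminus) and dienone 15 tautomerises to the phenol, so that the alkyne ends up inserted into the former C(=O)–C(sp2) bond of the cyclobutenone. The closest known reaction type is the Danheiser benzannulation of cyclobutenones with alkoxy- or siloxyalkynes. No stereocentre is formed: the stereogenic ring carbon of 10 becomes aromatic (both epimers converge) and the cyclobutane and hexanoate centres are not touched. The step needs regiocontrol in the [2+2], which the polarisation of the ynol ether secures, placing OEt meta to the new OH and next to the cyclobutylmethyl-bearing carbon; excess alkyne should suppress acylation of the product phenol by the vinylketene.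

Step 8
Reactants: 17 (4S)-4-benzyl-3-propanoyl-1,3-oxazolidin-2-one
Product: 18 (4S)-4-benzyl-3-[(2S,3R)-3-hydroxy-2-methylbutanoyl]-1,3-oxazolidin-2-one
Conditions: Bu2BOTf, i-Pr2NEt, CH2Cl2, −78 °C; acetaldehyde, −78 → 0 °C; then H2O2, MeOH, pH 7 buffer
Reagents that add atoms: acetaldehyde (CC=O)
Why: Evans syn-aldol reaction: the Z-boron enolate should add through a chair transition state on the face left open by the benzyl group, which sets both the (2S) and (3R) centres.

Step 9
Reactants: 18 aldol adduct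
Product: 19 (4S)-4-benzyl-3-[(2S,3R)-3-(tert-butyldimethylsilyloxy)-2-methylbutanoyl]-1,3-oxazolidin-2-one
Conditions: TBSOTf, 2,6-lutidine, CH2Cl2, 0 °C
Reagents that add atoms: tert-butyldimethylsilyl trifluoromethanesulfonate (CC(C)(C)[Si](C)(C)OS(=O)(=O)C(F)(F)F)
Why: Silylation of the secondary alcohol blocks retro-aldol cleavage and elimination in the following steps.

Step 10
Reactants: 19 silyl ether
Product: 20 (2S,3R)-3-(tert-butyldimethylsilyloxy)-2-methylbutanoic acid
Conditions: LiOH, H2O2, THF/H2O, 0 °C; Na2SO3; then HCl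
Reagents that add atoms: hydrogen peroxide (OO)
Why: Hydroperoxide attacks the exocyclic imide carbonyl selectively, so the auxiliary should be released without epimerising the α-centre.

Step 11
Reactants: 16 phenol, 20 silyloxy acid
Product: 22 aryl ketone (methyl (3S)-3-[3-{[(1S,3R)-2,2-dimethyl-3-(prop-1-en-2-yl)cyclobutyl]methyl}-5-[(2S,3R)-3-(tert-butyldimethylsilyloxy)-2-methylbutanoyl]-4-ethoxy-6-hydroxy-2-(triisopropylsilyloxy)phenyl]hexanoate), via acid chloride 21 (not isolated)
Conditions: 20, 1-chloro-N,N,2-trimethylprop-1-en-1-amine (Ghosez reagent), CH2Cl2, 0 °C; then 16, SnCl4, 2,6-di-tert-butylpyridine, CH2Cl2, −78 → −30 °C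
Reagents that add atoms: none
Why: Friedel–Crafts acylation can only occur at the single unsubstituted ring carbon, which is ortho to the phenol and to the ethoxy group and para to the siloxy group; the hindered pyridine removes HCl so that the isopropenylcyclobutane and the silyl ethers should survive.

Step 12
Reactants: 22 aryl ketone
Product: 23 methyl (3S)-3-[3-{[(1S,3R)-2,2-dimethyl-3-(prop-1-en-2-yl)cyclobutyl]methyl}-4-ethoxy-2,6-dihydroxy-5-[(2S,3R)-3-hydroxy-2-methylbutanoyl]phenyl]hexanoate
Conditions: HF·pyridine, pyridine, THF, 0 °C → rt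
Reagents that add atoms: none
Why: Buffered, mildly acidic fluoride should remove both silyl groups without the retro-aldol cleavage or α-epimerisation that a basic fluoride source could cause in the β-hydroxy ketone.

Step 13
Reactants: 23 dihydroxy ketone
Product: 25 methyl ester of the target (methyl (3S)-3-[(2R,3S,8R)-8-{[(1S,3R)-2,2-dimethyl-3-(prop-1-en-2-yl)cyclobutyl]methyl}-5-hydroxy-2,3-dimethyl-8-(3-methylbut-2-en-1-yl)-4,7-dioxo-3,4,7,8-tetrahydro-2H-chromen-6-yl]hexanoate), via ethoxy dienone 24 (not isolated)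
Conditions: Pd2(dba)3·CHCl3 (2.5 mol %), (R,R)-DACH-phenyl Trost ligand (7.5 mol %), prenyl acetate, Et3N, toluene, 0 °C → rt; then AcOH, 50 °C
Reagents that add atoms: prenyl acetate (CC(C)=CCOC(C)=O)
Why: Zerovalent palladium ionises prenyl acetate to a π-prenyl complex, which the phenoxide para to the acyl group should attack at the unsubstituted allyl terminus through its less hindered ortho carbon, the one bearing the cyclobutylmethyl group (Tsuji–Trost-type allylic dearomatisation of a phenol, with O-allylation reversible under the catalyst); the chiral ligand is relied on for the face selection that sets the (R)-quaternary centre, the (S,S)-ligand being used instead should the sense prove opposite, and acetic acid then promotes 6-endo addition–elimination of the side-chain hydroxyl at the β-ethoxy enone carbon of 24, closing the pyranone with retention at both methyl-bearing centres (syn chain gives the cis ring).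

Step 14
Reactants: 25 methyl ester
Product: 26 target acid, (3S)-3-[(2R,3S,8R)-8-{[(1S,3R)-2,2-dimethyl-3-(prop-1-en-2-yl)cyclobutyl]methyl}-5-hydroxy-2,3-dimethyl-8-(3-methylbut-2-en-1-yl)-4,7-dioxo-3,4,7,8-tetrahydro-2H-chromen-6-yl]hexanoic acid
Conditions: LiOH, THF/H2O, 0 °C → rt; then 1 M HCl to pH 3, 0 °C
Reagents that add atoms: lithium hydroxide ([Li+].[OH-])
Why: Saponification of the unhindered methyl ester; under the base the β-triketone is present as its delocalised enolate, which should protect the pyranone from ring opening and its α-methyl centre from epimerisation.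

**Compound list**

1 | (1R,5R)-(+)-α-pinene, (1R,5R)-2,6,6-trimethylbicyclo[3.1.1]hept-2-ene | CC1=CC[C@@H]2C[C@H]1C2(C)C | starting material
2 | cis-pinonic acid, 2-[(1S,3S)-3-acetyl-2,2-dimethylcyclobutyl]acetic acid | CC(=O)[C@H]1C[C@@H](CC(=O)O)C1(C)C | intermediate
3 | methyl 2-[(1S,3S)-3-acetyl-2,2-dimethylcyclobutyl]acetate | CC(=O)[C@H]1C[C@@H](CC(=O)OC)C1(C)C | intermediate
4 | methyl 2-[(1S,3R)-2,2-dimethyl-3-(prop-1-en-2-yl)cyclobutyl]acetate | C=C(C)[C@H]1C[C@@H](CC(=O)OC)C1(C)C | intermediate
5 | siloxyalkyne, triisopropyl({3-[(1S,3R)-2,2-dimethyl-3-(prop-1-en-2-yl)cyclobutyl]prop-1-yn-1-yl}oxy)silane | C=C(C)[C@H]1C[C@@H](CC#CO[Si](C(C)C)(C(C)C)C(C)C)C1(C)C | intermediate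
6 | 3-propylglutaric anhydride (4-propyloxane-2,6-dione) | CCCC1CC(=O)OC(=O)C1 | starting material
7 | (3R)-3-(2-methoxy-2-oxoethyl)hexanoic acid | OC(=O)C[C@@H](CCC)CC(=O)OC | intermediate
8 | acid chloride, methyl (3S)-3-(2-chloro-2-oxoethyl)hexanoate (not isolated) | ClC(=O)C[C@@H](CCC)CC(=O)OC | intermediate
9 | ketene, methyl (3S)-5-oxo-3-propylpent-4-enoate (not isolated) | O=C=C[C@@H](CCC)CC(=O)OC | intermediate
10 | 3-siloxycyclobutenone, methyl (3S)-3-[3-{[(1S,3R)-2,2-dimethyl-3-(prop-1-en-2-yl)cyclobutyl]methyl}-4-oxo-2-(triisopropylsilyloxy)cyclobut-2-en-1-yl]hexanoate, both epimers at the ring CH | C=C(C)[C@H]1C[C@@H](CC2=C(O[Si](C(C)C)(C(C)C)C(C)C)C([C@@H](CCC)CC(=O)OC)C2=O)C1(C)C | intermediate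
11 | ethoxyacetylene (ethoxyethyne) | CCOC#C | starting material
12 | vinylketene, methyl (3S)-6-{[(1S,3R)-2,2-dimethyl-3-(prop-1-en-2-yl)cyclobutyl]methyl}-7-oxo-3-propyl-5-(triisopropylsilyloxy)hepta-4,6-dienoate (not isolated) | C=C(C)[C@H]1C[C@@H](CC(=C=O)C(O[Si](C(C)C)(C(C)C)C(C)C)=C[C@@H](CCC)CC(=O)OC)C1(C)C | intermediate
13 | vinylcyclobutenone, methyl (3S)-5-[1-{[(1S,3R)-2,2-dimethyl-3-(prop-1-en-2-yl)cyclobutyl]methyl}-2-ethoxy-4-oxocyclobut-2-en-1-yl]-3-propyl-5-(triisopropylsilyloxy)pent-4-enoate (not isolated) | C=C(C)[C@H]1C[C@@H](CC2(C(O[Si](C(C)C)(C(C)C)C(C)C)=C[C@@H](CCC)CC(=O)OC)C(=O)C=C2OCC)C1(C)C | intermediate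
14 | dienylketene, methyl (3S)-6-{[(1S,3R)-2,2-dimethyl-3-(prop-1-en-2-yl)cyclobutyl]methyl}-7-ethoxy-9-oxo-3-propyl-5-(triisopropylsilyloxy)nona-4,6,8-trienoate (not isolated) | C=C(C)[C@H]1C[C@@H](CC(C(O[Si](C(C)C)(C(C)C)C(C)C)=C[C@@H](CCC)CC(=O)OC)=C(OCC)C=C=O)C1(C)C | intermediate
15 | cyclohexadienone, methyl (3S)-3-[3-{[(1S,3R)-2,2-dimethyl-3-(prop-1-en-2-yl)cyclobutyl]methyl}-4-ethoxy-6-oxo-2-(triisopropylsilyloxy)cyclohexa-2,4-dien-1-yl]hexanoate (not isolated) | C=C(C)[C@H]1C[C@@H](CC2=C(O[Si](C(C)C)(C(C)C)C(C)C)C([C@@H](CCC)CC(=O)OC)C(=O)C=C2OCC)C1(C)C | intermediate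
16 | phenol, methyl (3S)-3-[3-{[(1S,3R)-2,2-dimethyl-3-(prop-1-en-2-yl)cyclobutyl]methyl}-4-ethoxy-6-hydroxy-2-(triisopropylsilyloxy)phenyl]hexanoate | C=C(C)[C@H]1C[C@@H](Cc2c(OCC)cc(O)c([C@@H](CCC)CC(=O)OC)c2O[Si](C(C)C)(C(C)C)C(C)C)C1(C)C | intermediate
17 | (4S)-4-benzyl-3-propanoyl-1,3-oxazolidin-2-one | CCC(=O)N1[C@@H](Cc2ccccc2)COC1=O | starting material
18 | (4S)-4-benzyl-3-[(2S,3R)-3-hydroxy-2-methylbutanoyl]-1,3-oxazolidin-2-one | C[C@@H](O)[C@H](C)C(=O)N1[C@@H](Cc2ccccc2)COC1=O | intermediate
19 | (4S)-4-benzyl-3-[(2S,3R)-3-(tert-butyldimethylsilyloxy)-2-methylbutanoyl]-1,3-oxazolidin-2-one | C[C@@H](O[Si](C)(C)C(C)(C)C)[C@H](C)C(=O)N1[C@@H](Cc2ccccc2)COC1=O | intermediate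
20 | (2S,3R)-3-(tert-butyldimethylsilyloxy)-2-methylbutanoic acid | C[C@@H](O[Si](C)(C)C(C)(C)C)[C@H](C)C(=O)O | intermediate
21 | (2S,3R)-3-(tert-butyldimethylsilyloxy)-2-methylbutanoyl chloride (not isolated) | C[C@@H](O[Si](C)(C)C(C)(C)C)[C@H](C)C(Cl)=O | intermediate
22 | aryl ketone, methyl (3S)-3-[3-{[(1S,3R)-2,2-dimethyl-3-(prop-1-en-2-yl)cyclobutyl]methyl}-5-[(2S,3R)-3-(tert-butyldimethylsilyloxy)-2-methylbutanoyl]-4-ethoxy-6-hydroxy-2-(triisopropylsilyloxy)phenyl]hexanoate | C=C(C)[C@H]1C[C@@H](Cc2c(OCC)c(C(=O)[C@@H](C)[C@@H](C)O[Si](C)(C)C(C)(C)C)c(O)c([C@@H](CCC)CC(=O)OC)c2O[Si](C(C)C)(C(C)C)C(C)C)C1(C)C | intermediate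
23 | methyl (3S)-3-[3-{[(1S,3R)-2,2-dimethyl-3-(prop-1-en-2-yl)cyclobutyl]methyl}-4-ethoxy-2,6-dihydroxy-5-[(2S,3R)-3-hydroxy-2-methylbutanoyl]phenyl]hexanoate | C=C(C)[C@H]1C[C@@H](Cc2c(OCC)c(C(=O)[C@@H](C)[C@@H](C)O)c(O)c([C@@H](CCC)CC(=O)OC)c2O)C1(C)C | intermediate
24 | ethoxy dienone, methyl (3S)-3-[(5R)-5-{[(1S,3R)-2,2-dimethyl-3-(prop-1-en-2-yl)cyclobutyl]methyl}-4-ethoxy-2-hydroxy-3-[(2S,3R)-3-hydroxy-2-methylbutanoyl]-5-(3-methylbut-2-en-1-yl)-6-oxocyclohexa-1,3-dien-1-yl]hexanoate (not isolated) | C=C(C)[C@H]1C[C@@H](C[C@@]2(CC=C(C)C)C(=O)C([C@@H](CCC)CC(=O)OC)=C(O)C(C(=O)[C@@H](C)[C@@H](C)O)=C2OCC)C1(C)C | intermediate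
25 | methyl ester of the target, methyl (3S)-3-[(2R,3S,8R)-8-{[(1S,3R)-2,2-dimethyl-3-(prop-1-en-2-yl)cyclobutyl]methyl}-5-hydroxy-2,3-dimethyl-8-(3-methylbut-2-en-1-yl)-4,7-dioxo-3,4,7,8-tetrahydro-2H-chromen-6-yl]hexanoate | C=C(C)[C@H]1C[C@@H](C[C@@]2(CC=C(C)C)C(=O)C([C@@H](CCC)CC(=O)OC)=C(O)C3=C2O[C@H](C)[C@H](C)C3=O)C1(C)C | intermediate
26 | target, (3S)-3-[(2R,3S,8R)-8-{[(1S,3R)-2,2-dimethyl-3-(prop-1-en-2-yl)cyclobutyl]methyl}-5-hydroxy-2,3-dimethyl-8-(3-methylbut-2-en-1-yl)-4,7-dioxo-3,4,7,8-tetrahydro-2H-chromen-6-yl]hexanoic acid | C=C(C)[C@H]1C[C@@H](C[C@@]2(CC=C(C)C)C(=O)C([C@@H](CCC)CC(=O)O)=C(O)C3=C2O[C@H](C)[C@H](C)C3=O)C1(C)C | target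

**Step count.** Total: 14 steps. Longest linear sequence: 10 steps (steps 1–4, 6, 7, 11–14).

**Steps most likely to fail**

1. Step 13. The ligand may give poor facial selectivity at the new quaternary carbon, and O-allylation or attack at the other ortho carbon may compete. Fallback: from 23 the allylation is run with the achiral catalyst Pd(PPh3)4 (prenyl acetate, Et3N, toluene; then AcOH, 50 °C), accepting both configurations at the quaternary carbon. Ethoxy dienone 24 should then form together with the epimeric ethoxy dienone F1. Under the acid, 24 cyclises to 25 and F1 cyclises to the epimeric pyranone ester F2. F2 and 25 are diastereomers and are separated by preparative HPLC, and the route is rejoined at 25.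

2. Step 7. The volatile alkyne may be lost, the [2+2] may be slow, or the vinylketene may be consumed by the product phenol. Fallback: from 10 the vinylketene 12 is trapped at 80 °C with 1,1-diethoxyethene, a more nucleophilic and less volatile ketenophile, by ketene–ketene acetal [2+2] to give the 3,3-diethoxycyclobutanone F3. Loss of ethanol from F3 on further heating or on silica gives vinylcyclobutenone 13, which rearranges through 14 and 15 to 16.

3. Step 11. Acid may damage the isopropenylcyclobutane, or acylation may stop at oxygen. Fallback: from 16 and 20 the phenol is esterified with DCC and DMAP in CH2Cl2 to the aryl ester F4. A photo-Fries rearrangement of F4 (hν 254 nm, hexane) then moves the acyl group to the only free ortho carbon and returns to 22 without any Lewis or Brønsted acid.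

**Further compounds**

F1 | step 13 | epimeric ethoxy dienone (quaternary-carbon epimer of 24) | C=C(C)[C@H]1C[C@@H](C[C@]2(CC=C(C)C)C(=O)C([C@@H](CCC)CC(=O)OC)=C(O)C(C(=O)[C@@H](C)[C@@H](C)O)=C2OCC)C1(C)C
F2 | step 13 | epimeric pyranone ester (quaternary-carbon epimer of 25) | C=C(C)[C@H]1C[C@@H](C[C@]2(CC=C(C)C)C(=O)C([C@@H](CCC)CC(=O)OC)=C(O)C3=C2O[C@H](C)[C@H](C)C3=O)C1(C)C
F3 | step 7 | 3,3-diethoxycyclobutanone from vinylketene 12 and 1,1-diethoxyethene | C=C(C)[C@H]1C[C@@H](CC2(C(O[Si](C(C)C)(C(C)C)C(C)C)=C[C@@H](CCC)CC(=O)OC)C(=O)CC2(OCC)OCC)C1(C)C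
F4 | step 11 | aryl ester of phenol 16 with acid 20 | C=C(C)[C@H]1C[C@@H](Cc2c(OCC)cc(OC(=O)[C@@H](C)[C@@H](C)O[Si](C)(C)C(C)(C)C)c([C@@H](CCC)CC(=O)OC)c2O[Si](C(C)C)(C(C)C)C(C)C)C1(C)C
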